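**Retrosynthetic overview**

- The glycerol ether chain is cut at C1–C8' (hydrogenation, Wittig), giving the C1 ketone of the 6-4-4-4 ladder and an eight-carbon phosphonium salt made from 1,8-dibromooctane and 2,2-dimethyl-1,3-dioxan-5-ol.
- The strategy rests on the edge-sharing of the cyclobutanes: ring B (C4-C5-C7-C12), ring C (C7-C8-C11-C12) and ring D (C8-C9-C10-C11) share the edges C7–C12 and C8–C11. Each two-carbon rung (C7/C12, then C8/C11, then C9/C10) is therefore added to the double bond of the ring before it, one carbon by cyclopropanation and the second as a carbene carbon that enlarges the three-membered ring to a cyclobutene.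
- Ring order: ring A comes from cyclohexa-1,4-diene; rings B, C and D follow, each by ethyl diazoacetate cyclopropanation, ester to aldehyde to tosylhydrazone, and aprotic Bamford–Stevens ring expansion. Ring D is last (C8–C9 bond, C9=C10).
- Absolute configuration comes from a desymmetrising hydroboration of the meso bicyclo[4.1.0]heptene with diisopinocampheylborane, which fixes the C1 oxygen. C7/C12 and C8/C11 follow from exo-face (anti) cyclopropanations, and C1 is set at the end by hydrogenation.

Key step: step 14

Numbering used throughout: ring carbons C1–C12 as in the target (C1 bears the chain, chain carbons C1'–C8'); ring A is C1–C6.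

Assumption: the sense of induction of diisopinocampheylborane is taken from cis-but-2-ene, where (−)-Ipc2BH gives (R)-butan-2-ol; this calls for (+)-Ipc2BH here, and the antipodal reagent is used if the alcohol proves to be the mirror image.

**Route**

Step 1
Reactants: 1 cyclohexa-1,4-diene; 2 ethyl diazoacetate
Product: 3 ethyl exo-bicyclo[4.1.0]hept-3-ene-7-carboxylate (meso)
Conditions: Rh2(OAc)4 (0.5 mol %), 1 (5 equiv), CH2Cl2, rt, 2 added over 10 h; exo isomer separated on silica
Reagents that add atoms: none
Why: Rhodium-carbenoid cyclopropanation of one of the two equivalent cis double bonds (excess diene suppresses double addition) should place the ester exo on the new three-membered ring, and the product is meso, so no absolute configuration is involved yet.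

Step 2
Reactants: 3 ethyl exo-bicyclo[4.1.0]hept-3-ene-7-carboxylate
Product: 5 ethyl (1S,3R,6R,7S)-3-hydroxybicyclo[4.1.0]heptane-7-carboxylate (OH trans to the cyclopropane), via borane adduct 4 (not isolated)
Conditions: (+)-Ipc2BH (1.3 equiv, from (−)-α-pinene), THF, −25 °C, 48 h; then 3 M aq NaOH, 30% H2O2, 0 °C to rt, 1 h; chromatography
Reagents that add atoms: hydrogen peroxide, OO
Why: Asymmetric hydroboration with diisopinocampheylborane and oxidation with retention should add boron syn on the alkene face opposite the cyclopropane and, under reagent control, at one of the two enantiotopic alkene carbons, which sets C1 as (R) and with it the absolute sense of the C4/C5 fusion; the minor adduct from the cyclopropane face is a separable diastereomer that must be removed because it leads into the mirror-image series, and the ester tolerates the brief cold alkaline peroxide.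

Step 3
Reactants: 5 ethyl (1S,3R,6R,7S)-3-hydroxybicyclo[4.1.0]heptane-7-carboxylate
Product: 6 tert-butyldimethylsilyl ether of 5
Conditions: TBSCl (1.2 equiv), imidazole (2.5 equiv), DMF, rt
Reagents that add atoms: tert-butyldimethylsilyl chloride, CC(C)(C)[Si](C)(C)Cl
Why: Standard silylation of an unhindered secondary alcohol gives an ether that survives carbenoids, hydride, hydrazide and hot aprotic base, with no change at any stereocentre.

Step 4
Reactants: 6 silyl ether ester
Product: 7 exo-aldehyde (C1-silyloxy bicyclo[4.1.0]heptane-7-carbaldehyde)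
Conditions: i-Bu2AlH (1.1 equiv), CH2Cl2, −78 °C; MeOH at −78 °C, then aq Rochelle salt
Reagents that add atoms: none
Why: Partial reduction of the ester by i-Bu2AlH at −78 °C should stop at the aluminium hemiacetal, which releases the aldehyde only on the cold quench, while silyl ether, cyclopropane and the exo configuration are untouched.

Step 5
Reactants: 7 exo-aldehyde
Product: 8 (E)-tosylhydrazone of 7
Conditions: TsNHNH2 (1.05 equiv), MeOH, 0 °C to rt
Reagents that add atoms: p-toluenesulfonyl hydrazide, Cc1ccc(cc1)S(=O)(=O)NN
Why: Condensation of an unhindered aldehyde with tosylhydrazide is fast without acid and should give the crystalline E-hydrazone.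

Step 6
Reactants: 8 (E)-tosylhydrazone
Product: 12 C1-silyloxy cis-bicyclo[4.2.0]oct-7-ene (rings A and B; C7=C12), via sodium salt 9 (not isolated), via diazoalkane 10 (not isolated), via carbene 11 (not isolated)
Conditions: NaH (1.05 equiv), THF, 0 °C; evaporate; 15-crown-5 (0.1 equiv), 1,4-dioxane (0.02 M), 100 °C, 1 h
Reagents that add atoms: none
Why: This is the aprotic Bamford–Stevens reaction, in which the salt loses sulfinate, the diazoalkane loses N2 and the cyclopropylcarbene enlarges by a 1,2-carbon shift to the cyclobutene, as is known for bicyclo[4.1.0]heptane-7-carbaldehyde tosylhydrazone; C4 and C5 are not involved, so the cis fusion is kept.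

Step 7
Reactants: 12 C1-silyloxy cis-bicyclo[4.2.0]oct-7-ene; 2 ethyl diazoacetate
Product: 13 tricyclic ester (rings A and B with a cyclopropane on C7–C12 anti to ring A; ester exo)
Conditions: Rh2(OAc)4 (1 mol %), CH2Cl2, rt, 2 (3 equiv) by syringe pump over 12 h; exo ester purified on silica
Reagents that add atoms: none
Why: Rhodium-carbenoid cyclopropanation of the strained cis-disubstituted cyclobutene should occur on its convex face, opposite ring A, which sets C7 and C12 with rings A and the new ring anti across ring B, and the ester prefers the exo position.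

Step 8
Reactants: 13 tricyclic ester
Product: 14 tricyclic exo-aldehyde
Conditions: i-Bu2AlH (1.1 equiv), CH2Cl2, −78 °C; MeOH at −78 °C, then aq Rochelle salt
Reagents that add atoms: none
Why: The same cold partial reduction of an ester is used, and the bicyclo[2.1.0]pentane is inert to the hydride at −78 °C.

Step 9
Reactants: 14 tricyclic exo-aldehyde
Product: 15 (E)-tosylhydrazone of 14
Conditions: TsNHNH2 (1.05 equiv), THF, 0 °C to rt; used without heating
Reagents that add atoms: p-toluenesulfonyl hydrazide, Cc1ccc(cc1)S(=O)(=O)NN
Why: Acid-free hydrazone condensation at or below room temperature leaves the strained bicyclopentane intact.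

Step 10
Reactants: 15 (E)-tosylhydrazone
Product: 19 C1-silyloxy tricycle with ring C as cyclobutene (rings A B C; C8=C11), via sodium salt 16 (not isolated), via diazoalkane 17 (not isolated), via carbene 18 (not isolated)
Conditions: NaH (1.05 equiv), THF, 0 °C; evaporate; 15-crown-5 (0.1 equiv), 1,4-dioxane (0.02 M), 100 °C, 1 h, then rapid cooling
Reagents that add atoms: none
Why: Proposed new method: the salt should lose sulfinate and then N2, and the singlet carbene on the exo carbon of the bicyclo[2.1.0]pentane should undergo the same 1,2-shift of a lateral cyclopropane bond (C7 or C12 moving to the carbene carbon) as in step 6, giving ring C as a cyclobutene without touching the C7/C12 stereocentres; the closest known reaction type is the aprotic Bamford–Stevens ring expansion of bicyclo[4.1.0]heptane-7-carbaldehyde tosylhydrazone, not yet shown on a bicyclo[2.1.0]pentane, and loss of acetylene from the carbene would only return 12.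

Step 11
Reactants: 19 tricyclic cyclobutene; 2 ethyl diazoacetate
Product: 20 tetracyclic ester (rings A B C with a cyclopropane on C8–C11 anti to ring B; ester exo)
Conditions: Rh2(OAc)4 (1 mol %), CH2Cl2, 0 °C to rt, 2 (3 equiv) by syringe pump over 12 h; exo ester purified on silica
Reagents that add atoms: none
Why: Rhodium-carbenoid cyclopropanation of the bicyclo[2.2.0]hex-2-ene double bond should take place on its exo face, opposite ring B, which sets C8 and C11 in the anti ladder arrangement, and Rh2(OAc)4 at room temperature does not isomerise the strained σ bonds.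

Step 12
Reactants: 20 tetracyclic ester
Product: 21 tetracyclic exo-aldehyde
Conditions: i-Bu2AlH (1.1 equiv), CH2Cl2, −78 °C; MeOH at −78 °C, then aq Rochelle salt
Reagents that add atoms: none
Why: Cold partial ester reduction as in steps 4 and 8, with the aldehyde kept cold and used at once.

Step 13
Reactants: 21 tetracyclic exo-aldehyde
Product: 22 (E)-tosylhydrazone of 21 (exo hydrazone on the 6-4-4-3 tetracycle)
Conditions: TsNHNH2 (1.05 equiv), THF, 0 °C to rt
Reagents that add atoms: p-toluenesulfonyl hydrazide, Cc1ccc(cc1)S(=O)(=O)NN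
Why: Neutral hydrazone condensation gives the carbene precursor without acid or heat that could open the central C8–C11 bond.

Step 14
Reactants: 22 (E)-tosylhydrazone
Product: 26 C1-silyloxy ladderene (rings A B C D; ring D cyclobutene with C9=C10), via sodium salt 23 (not isolated), via diazoalkane 24 (not isolated), via carbene 25 (not isolated)
Conditions: NaH (1.05 equiv), THF, 0 °C; evaporate; 15-crown-5 (0.1 equiv), 1,4-dioxane (0.02 M), 100 °C, 1 h, then rapid cooling; product kept below 40 °C
Reagents that add atoms: none
Why: Proposed new method: the deprotonated hydrazone 23 should lose p-toluenesulfinate to give diazoalkane 24, which loses N2 to the singlet carbene 25; in its bisected conformer the empty p orbital at C9 lies along the bent C10–C8 bond (or the equivalent C10–C11 bond), so C8 shifts from C10 to C9 with its bonding pair while the carbene lone pair closes the C9=C10 π bond, and the conversion of the divalent carbon into an alkene carbon pays for the reaction even though one highly strained bicycle is exchanged for another. The closest known reaction type is the aprotic Bamford–Stevens ring expansion of cyclopropylcarbenes to cyclobutenes, as used in step 6, which has not been shown on a bicyclo[2.1.0]pentane-5-carbaldehyde hydrazone. Ring D closes by ring enlargement (a 1,2-carbon shift turning the three-membered ring into a four-membered one), not by an exo or endo cyclisation. No stereocentre is created: C8 migrates with retention and C11 is not touched, so the anti geometry fixed in step 11 is carried over, and either lateral bond may migrate because C9 and C10 carry only hydrogen. The step needs the 1,2-carbon shift to win over loss of acetylene (which only returns 19), over 1,2-hydrogen shift, over azine formation and over any cationic pathway; the exo position of the carbene, the strictly aprotic salt, high dilution and the 100 °C ceiling (above which the bicyclo[2.2.0]hexene unit opens to a cyclohexadiene) are meant to secure this.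

Step 15
Reactants: 26 C1-silyloxy ladderene
Product: 27 C1-silyloxy ladderane (ring D saturated)
Conditions: 2-nitrobenzenesulfonylhydrazide (4 equiv), Et3N, CH2Cl2, rt
Reagents that add atoms: none
Why: Diimide generated in the flask transfers H2 syn to the strained cyclobutene at room temperature without a metal, so the ladder σ bonds are not hydrogenolysed and no stereocentre changes.

Step 16
Reactants: 27 C1-silyloxy ladderane
Product: 28 ladderane C1 alcohol (OH trans to ring B)
Conditions: n-Bu4NF (1.5 equiv), THF, rt; aqueous work-up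
Reagents that add atoms: none
Why: Fluoride cleaves the Si–O bond of the secondary silyl ether, and the hydrocarbon ladder is inert.

Step 17
Reactants: 28 ladderane C1 alcohol
Product: 29 ladderane C1 ketone
Conditions: Dess–Martin periodinane (1.3 equiv), NaHCO3, CH2Cl2, 0 °C to rt
Reagents that add atoms: none
Why: Neutral Dess–Martin oxidation gives the ketone, whose α-carbons C2 and C6 are both CH2 groups, so no stereocentre can epimerise.

Step 18
Reactants: 30 2,2-dimethyl-1,3-dioxan-5-ol; 31 1,8-dibromooctane
Product: 33 5-[(8-bromooctyl)oxy]-2,2-dimethyl-1,3-dioxane, via sodium alkoxide 32 (not isolated)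
Conditions: NaH (1.1 equiv), DMF, 0 °C; then 31 (3 equiv), rt, 12 h; excess 31 recovered
Reagents that add atoms: none
Why: Williamson etherification of the secondary alkoxide with a primary bromide, with the dibromide in excess so that mono-alkylation dominates.

Step 19
Reactants: 33 5-[(8-bromooctyl)oxy]-2,2-dimethyl-1,3-dioxane
Product: 34 {8-[(2,2-dimethyl-1,3-dioxan-5-yl)oxy]octyl}triphenylphosphonium bromide
Conditions: PPh3 (1.2 equiv), K2CO3 (0.05 equiv), MeCN, 80 °C, 24 h
Reagents that add atoms: triphenylphosphine, c1ccc(cc1)P(c1ccccc1)c1ccccc1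
Why: SN2 quaternisation of triphenylphosphine by the primary bromide, with a trace of carbonate to keep the acetonide free of HBr.

Step 20
Reactants: 29 ladderane C1 ketone; 34 phosphonium bromide
Product: 36 C1 exocyclic alkene carrying the glycerol acetonide chain (E/Z mixture), via phosphonium ylide 35 (not isolated)
Conditions: 34 (1.5 equiv), NaN(SiMe3)2 (1.45 equiv), THF, 0 °C; then 29, 0 °C to 50 °C
Reagents that add atoms: none
Why: Wittig olefination of a cyclohexanone-type ketone with a non-stabilised ylide forms the C1=C8' bond; the alkene geometry is irrelevant because the bond is reduced next.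

Step 21
Reactants: 36 C1 exocyclic alkene
Product: 37 acetonide of the target (C1 chain cis to ring B)
Conditions: H2 (1 atm), 5% Rh/Al2O3, EtOAc, rt
Reagents that add atoms: none
Why: Heterogeneous syn hydrogenation of the trisubstituted exocyclic alkene should deliver hydrogen to C1 from the face that carries H4 and H5, because C7 on C5 shields the other face in a 1,3-relationship; this puts H1 cis to H4/H5 and the chain cis to ring B as in the target, and rhodium on alumina is chosen to limit double-bond migration.

Step 22
Reactants: 37 acetonide of the target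
Product: 38 CNP0193334.1
Conditions: AcOH/H2O/THF (3:1:1), 40 °C
Reagents that add atoms: none
Why: Mild acid hydrolysis of the isopropylidene acetal frees the 1,3-diol, and the ether link and the saturated ladder are stable to aqueous acetic acid.

**Compound list**

1 | cyclohexa-1,4-diene | C1=CCC=CC1 | starting material
2 | ethyl diazoacetate | CCOC(=O)C=[N+]=[N-] | starting material
3 | ethyl exo-bicyclo[4.1.0]hept-3-ene-7-carboxylate (meso, ester trans to the six-membered ring) | C1=CC[C@@H]2[C@H](C1)[C@H]2C(=O)OCC | intermediate
4 | diisopinocampheylborane adduct of 3 (boron at C1, trans to the cyclopropane) | B([C@@H]1CC[C@@H]2[C@H](C1)[C@H]2C(=O)OCC)([C@H]1C[C@H]2C[C@@H]([C@@H]1C)C2(C)C)[C@H]1C[C@H]2C[C@@H]([C@@H]1C)C2(C)C | intermediate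
5 | ethyl (1S,3R,6R,7S)-3-hydroxybicyclo[4.1.0]heptane-7-carboxylate (OH trans to the cyclopropane, ester exo) | O[C@@H]1CC[C@@H]2[C@H](C1)[C@H]2C(=O)OCC | intermediate
6 | tert-butyldimethylsilyl ether of 5 | CC(C)(C)[Si](C)(C)O[C@@H]1CC[C@@H]2[C@H](C1)[C@H]2C(=O)OCC | intermediate
7 | C1-silyloxy bicyclo[4.1.0]heptane-7-exo-carbaldehyde | CC(C)(C)[Si](C)(C)O[C@@H]1CC[C@@H]2[C@H](C1)[C@H]2C=O | intermediate
8 | (E)-tosylhydrazone of 7 | CC(C)(C)[Si](C)(C)O[C@@H]1CC[C@@H]2[C@H](C1)[C@H]2/C=N/NS(=O)(=O)c3ccc(C)cc3 | intermediate
9 | sodium salt of 8 | CC(C)(C)[Si](C)(C)O[C@@H]1CC[C@@H]2[C@H](C1)[C@H]2/C=N/[N-]S(=O)(=O)c3ccc(C)cc3.[Na+] | intermediate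
10 | 7-exo-diazomethyl bicyclo[4.1.0]heptane from 9 | CC(C)(C)[Si](C)(C)O[C@@H]1CC[C@@H]2[C@H](C1)[C@H]2C=[N+]=[N-] | intermediate
11 | cyclopropylcarbene from 10 | CC(C)(C)[Si](C)(C)O[C@@H]1CC[C@@H]2[C@H](C1)[C@H]2[CH] | intermediate
12 | C1-silyloxy cis-bicyclo[4.2.0]oct-7-ene (rings A and B, C7=C12, silyloxy trans to ring B) | CC(C)(C)[Si](C)(C)O[C@@H]1CC[C@@H]2[C@H](C1)C=C2 | intermediate
13 | tricyclic ester: rings A and B with a cyclopropane on C7–C12 anti to ring A, ester exo | CC(C)(C)[Si](C)(C)O[C@@H]1CC[C@@H]2[C@H](C1)[C@H]1[C@H](C(=O)OCC)[C@@H]21 | intermediate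
14 | tricyclic exo-aldehyde from 13 | CC(C)(C)[Si](C)(C)O[C@@H]1CC[C@@H]2[C@H](C1)[C@H]1[C@H](C=O)[C@@H]21 | intermediate
15 | (E)-tosylhydrazone of 14 | CC(C)(C)[Si](C)(C)O[C@@H]1CC[C@@H]2[C@H](C1)[C@H]1[C@H](/C=N/NS(=O)(=O)c3ccc(C)cc3)[C@@H]21 | intermediate
16 | sodium salt of 15 | CC(C)(C)[Si](C)(C)O[C@@H]1CC[C@@H]2[C@H](C1)[C@H]1[C@H](/C=N/[N-]S(=O)(=O)c3ccc(C)cc3)[C@@H]21.[Na+] | intermediate
17 | exo-diazomethyl tricycle from 16 | CC(C)(C)[Si](C)(C)O[C@@H]1CC[C@@H]2[C@H](C1)[C@H]1[C@H](C=[N+]=[N-])[C@@H]21 | intermediate
18 | carbene from 17 | CC(C)(C)[Si](C)(C)O[C@@H]1CC[C@@H]2[C@H](C1)[C@H]1[C@H]([CH])[C@@H]21 | intermediate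
19 | C1-silyloxy 6-4-4 tricycle with ring C as cyclobutene (C8=C11), rings A and C anti across ring B | CC(C)(C)[Si](C)(C)O[C@@H]1CC[C@@H]2[C@H](C1)[C@H]1C=C[C@@H]21 | intermediate
20 | tetracyclic ester: rings A B C with a cyclopropane on C8–C11 anti to ring B, ester exo | CC(C)(C)[Si](C)(C)O[C@@H]1CC[C@@H]2[C@H](C1)[C@H]1[C@@H]3[C@@H](C(=O)OCC)[C@@H]3[C@@H]21 | intermediate
21 | tetracyclic exo-aldehyde from 20 | CC(C)(C)[Si](C)(C)O[C@@H]1CC[C@@H]2[C@H](C1)[C@H]1[C@@H]3[C@@H](C=O)[C@@H]3[C@@H]21 | intermediate
22 | (E)-tosylhydrazone of 21 (exo, on the 6-4-4-3 tetracycle; C1 silyloxy trans to ring B) | CC(C)(C)[Si](C)(C)O[C@@H]1CC[C@@H]2[C@H](C1)[C@H]1[C@@H]3[C@@H](/C=N/NS(=O)(=O)c4ccc(C)cc4)[C@@H]3[C@@H]21 | intermediate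
23 | sodium salt of 22 | CC(C)(C)[Si](C)(C)O[C@@H]1CC[C@@H]2[C@H](C1)[C@H]1[C@@H]3[C@@H](/C=N/[N-]S(=O)(=O)c4ccc(C)cc4)[C@@H]3[C@@H]21.[Na+] | intermediate
24 | exo-diazomethyl tetracycle from 23 | CC(C)(C)[Si](C)(C)O[C@@H]1CC[C@@H]2[C@H](C1)[C@H]1[C@@H]3[C@@H](C=[N+]=[N-])[C@@H]3[C@@H]21 | intermediate
25 | carbene from 24 | CC(C)(C)[Si](C)(C)O[C@@H]1CC[C@@H]2[C@H](C1)[C@H]1[C@@H]3[C@@H]([CH])[C@@H]3[C@@H]21 | intermediate
26 | C1-silyloxy ladderene (rings A B C D, ring D cyclobutene C9=C10, all fusions cis, neighbouring rings anti) | CC(C)(C)[Si](C)(C)O[C@@H]1CC[C@@H]2[C@H](C1)[C@H]1[C@@H]3C=C[C@@H]3[C@@H]21 | intermediate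
27 | C1-silyloxy ladderane (ring D saturated) | CC(C)(C)[Si](C)(C)O[C@@H]1CC[C@@H]2[C@H](C1)[C@H]1[C@@H]3CC[C@@H]3[C@@H]21 | intermediate
28 | ladderane C1 alcohol (OH trans to ring B) | O[C@@H]1CC[C@@H]2[C@H](C1)[C@H]1[C@@H]3CC[C@@H]3[C@@H]21 | intermediate
29 | ladderane C1 ketone | O=C1CC[C@@H]2[C@H](C1)[C@H]1[C@@H]3CC[C@@H]3[C@@H]21 | intermediate
30 | 2,2-dimethyl-1,3-dioxan-5-ol | CC1(C)OCC(O)CO1 | starting material
31 | 1,8-dibromooctane | BrCCCCCCCCBr | starting material
32 | sodium 2,2-dimethyl-1,3-dioxan-5-olate | CC1(C)OCC([O-])CO1.[Na+] | intermediate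
33 | 5-[(8-bromooctyl)oxy]-2,2-dimethyl-1,3-dioxane | CC1(C)OCC(CO1)OCCCCCCCCBr | intermediate
34 | {8-[(2,2-dimethyl-1,3-dioxan-5-yl)oxy]octyl}triphenylphosphonium bromide | CC1(C)OCC(CO1)OCCCCCCCC[P+](c1ccccc1)(c1ccccc1)c1ccccc1.[Br-] | intermediate
35 | phosphonium ylide from 34 | CC1(C)OCC(CO1)OCCCCCCCC=P(c1ccccc1)(c1ccccc1)c1ccccc1 | intermediate
36 | C1 exocyclic alkene with the glycerol acetonide chain (E/Z mixture) | CC1(C)OCC(CO1)OCCCCCCCC=C1CC[C@@H]2[C@H](C1)[C@H]1[C@@H]3CC[C@@H]3[C@@H]21 | intermediate
37 | acetonide of the target (chain at C1 cis to ring B) | CC1(C)OCC(CO1)OCCCCCCCC[C@H]1CC[C@@H]2[C@H](C1)[C@H]1[C@@H]3CC[C@@H]3[C@@H]21 | intermediate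
38 | CNP0193334.1, 2-O-[8-(ladderanyl)octyl]glycerol | OCC(CO)OCCCCCCCC[C@H]1CC[C@@H]2[C@H](C1)[C@H]1[C@@H]3CC[C@@H]3[C@@H]21 | target

**Step count**

Total: 22 steps. Longest linear sequence: 20 steps (steps 1–17 and 20–22, from cyclohexa-1,4-diene); steps 18–19 form the side branch.

**Steps most likely to fail, with fallbacks**

Step 14. The carbene on the bicyclo[2.1.0]pentane may lose acetylene instead of rearranging, the weak central C8–C11 bond may cleave, or the bicyclo[2.2.0]hexene unit of the product may open thermally during the thermolysis. The fallback builds ring D by photocycloaddition and sets out from 19. Acetophenone-sensitised [2+2] photocycloaddition of 19 with maleic anhydride (acetone, Pyrex filter, 0 °C) should add on the exo face of the cyclobutene and give the ring D anhydride F1. Hydrolysis with water in THF/pyridine gives the cis-diacid F2. Oxidative bis-decarboxylation with Pb(OAc)4 in pyridine at 50 °C then gives the cyclobutene, and the route is rejoined at 26.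

Step 10. The same carbene behaviour one ring earlier carries the same risks: fragmentation back to 12, opening of the bicyclopentane, or thermal loss of the first bicyclo[2.2.0]hexene. The fallback sets out from 12. Sensitised [2+2] photocycloaddition of 12 with maleic anhydride on the convex face gives the ring C anhydride F3, hydrolysis gives the cis-diacid F4, and Pb(OAc)4 bis-decarboxylation in pyridine forms the C8=C11 double bond. The route is rejoined at 19.

Step 21. Facial selectivity in the hydrogenation may be poor, or the double bond may migrate into ring A before reduction; either would give C1 epimers that are hard to separate. The fallback sets C1 by substitution with inversion instead and sets out from 28, whose C1–O bond is trans to ring B. Tosylation (TsCl, pyridine, DMAP) gives the ladderane tosylate F5 with retention. The Grignard reagent F6 is prepared from bromide 33 and Mg in THF. Coupling of F5 with F6 under CuI (10 mol %), TMEDA and LiOMe in THF at 0 °C, a known stereoinvertive SN2 alkylation of secondary tosylates, should place the chain cis to ring B. The route is rejoined at 37, and steps 17, 19 and 20 are then not needed.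

**Further compounds**

F1 | step 14 | ring D maleic anhydride photoadduct of 19 (anhydride ring anti to ring C) | CC(C)(C)[Si](C)(C)O[C@@H]1CC[C@@H]2[C@H](C1)[C@H]1[C@@H]3[C@H]4C(=O)OC(=O)[C@H]4[C@@H]3[C@@H]21
F2 | step 14 | cis-9,10-dicarboxylic acid of the C1-silyloxy ladderane | CC(C)(C)[Si](C)(C)O[C@@H]1CC[C@@H]2[C@H](C1)[C@H]1[C@@H]3[C@@H](C(=O)O)[C@@H](C(=O)O)[C@@H]3[C@@H]21
F3 | step 10 | ring C maleic anhydride photoadduct of 12 (anhydride ring anti to ring A) | CC(C)(C)[Si](C)(C)O[C@@H]1CC[C@@H]2[C@H](C1)[C@H]1[C@@H]3C(=O)OC(=O)[C@@H]3[C@@H]21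
F4 | step 10 | cis-8,11-dicarboxylic acid of the C1-silyloxy 6-4-4 tricycle | CC(C)(C)[Si](C)(C)O[C@@H]1CC[C@@H]2[C@H](C1)[C@H]1[C@H](C(=O)O)[C@H](C(=O)O)[C@@H]21
F5 | step 21 | ladderane C1 p-toluenesulfonate (OTs trans to ring B) | Cc1ccc(cc1)S(=O)(=O)O[C@@H]1CC[C@@H]2[C@H](C1)[C@H]1[C@@H]3CC[C@@H]3[C@@H]21
F6 | step 21 | {8-[(2,2-dimethyl-1,3-dioxan-5-yl)oxy]octyl}magnesium bromide | CC1(C)OCC(CO1)OCCCCCCCC[Mg]Br
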